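I know none of the constants of this flask, so I start from what needs none: counting reagent. By the suspected steps each target takes one reagent and each side product two. Elm's first reading adds up to 1.40 mM against a charge of 1.4 mM, which leaves 0 mM of reagent beside 36.6% of substrate, so reagent is the limiting reagent. Elm's four readings pooled give a ratio of target to side product of 8.65, and so 1.23: this is the reagent price of target, the reagent used per target made. Once reagent and intermediate have both gone, target is the reagent charge divided by this price.

| flask | substrate | reagent | remark | time |
|---|---|---|---|---|
| elm | 2 mM | 1.4 mM | the very flask that is asked about, followed so far |  |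
| larch | 1.3 mM | 1.4 mM | run made earlier |  |
| flask | 2.0 mM | 1.40 mM |  | 25 min |

| run | time / min | target / % | side product / % | substrate / % |
|---|---|---|---|---|
| elm | 0.667 | 56.4 | 6.8 | 36.6 |
| elm | 1.33 | 57.3 | 6.0 | 36.5 |
| elm | 3.00 | 57.0 | 6.4 | 36.5 |
| elm | 8.00 | 56.8 | 7.1 | 36.8 |
| larch | 2.00 | 82.8 | 12.7 | 4.9 |
| larch | 6.00 | 83.2 | 12.4 | 4.9 |
| larch | 12.0 | 84.9 | 12.5 | 4.4 |
| larch | 20.0 | 83.0 | 11.7 | 4.2 |

(scatter of a reading: 0.5 percentage points)

1. ratio of target to side product at 1.0 s
2. ratio of target to side product at 40 s
3. ratio of target to side product at 25 min
4. which of target and side product there is more of at 25 min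

- what is said of target includes crystals
- crystals is a solid; its amount is given per volume of the solution
- on the list of suspects stand: crystals <-> target; substrate + reagent <-> intermediate; intermediate -> target; reagent + intermediate -> side product

Time first: by hand, with reagent at that count I expect target to stay where it is, and elm's target reads 56.4% at 0.667 min and 56.8% at 8.00 min, flat within the scatter of 0.5 percentage points. Substrate next: by hand, at a set reagent charge, target in mM follows the price. Larch at 1.3 mM reads a ratio of 6.77 and a price of 1.30, so target is 1.08 mM there against 1.14 mM in elm. In logarithms, the ratio read from these two runs climbs as the substrate charge to the power 0.568. Reagent last: both runs carry 1.4 mM, so the readings show nothing of it.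

For this flask I commit to a ratio of 8.65 at 40 s and at 25 min, with target ahead; the earliest reading stands at 0.667 min, and at 1.0 s I give no figure. The forecast says 2.5, 8.5 and 8.6 with target ahead, and calls the earliest value “poorly constrained because the timescale is unresolved”.

The flask gives 3.29, 8.92 and 8.92, and at 25 min it holds target at 57.2% and side product at 6.41%.

    crystals ⇌ target, rate k1*(cs1 - [target]) while solid is left; crystals form when [target] > cs1 (solubility = 0.850 mM, k = 2.10 /s)
    substrate + reagent ⇌ intermediate (K = 12000 /M, k = 350 /M/s)
    intermediate → target (k = 0.440 /s)
    reagent + intermediate → side product (k = 140 /M/s)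

Substrate and reagent make intermediate, half of that step's turnover being done by 1.11 s, and intermediate goes on to target, half by 0.0565 min, while reagent beside it takes some into side product. By 2.50 min reagent stands at 0% and intermediate at 0%, with substrate at 36.4%, and at 250 min substrate still stands at 36.4%. The flask's own ratio of 8.92 makes the price 1.22, which gives this flask 57.2% of target, and it holds 57.2%. With 5.0 mM of substrate the ratio is 18.7, so the price falls to 1.11, which gives 25.3% of target, and that flask holds 25.3%.

The runs were generated by integration for an exercise, noise included.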